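**Plan**

1. Target: (2Z,6E)-9-[(2S)-6-hydroxy-2,7,8-trimethyl-2H-chromen-2-yl]-6-methyl-2-(4-methylpent-3-en-1-yl)nona-2,6-dienoic acid; ring A is the benzene ring, ring B the pyran ring (O1, C2, C3, C4, C4a, C8a).
2. Retrosynthetic cuts, in order: ester O–CH3 and aryl O–Si; C4–H (the C3=C4 alkene goes back to a C4 ketone); C2–CH3; then C2–C3 together with O1–C8a (ring B opens to an aryl methyl ketone and a side-chain ester); the C=C(CO2Me) bond of the chain; the allyl–CH2CO2Me bond.
3. Enabling feature: C3=C4 is conjugated with ring A and C8a is ortho to C4a. With C4 carried as a carbonyl, C3–H is acidic, a C8a–F bond is open to substitution by oxygen, and after closure C2 is the β-carbon of a planar enone.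
4. Forward: the side-chain diester is built from geranyl bromide, the fluoro ketone from 4-fluoro-2,3-dimethylphenol (ring A is bought). Step 8 joins them and closes ring B; then come the C2 methyl, removal of the C4 oxygen to leave C3=C4, and deprotection.
5. Stereochemistry: 6E comes with geranyl bromide, 2Z from a Still–Gennari olefination. C2 (S) comes from a copper-catalysed enantioselective methyl addition to the Re face of C2 of the flat chromone, where the catalyst has to tell ring faces apart and not methyl from chain.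

Key step: step 8

Assumption: 4-fluoro-2,3-dimethylphenol, geranyl bromide and 5-bromo-2-methylpent-2-ene are taken as catalogue compounds.

**Route**

Step 1
Reactants: 1 geranyl bromide [(2E)-1-bromo-3,7-dimethylocta-2,6-diene]; 2 methyl acetate
Product: 4 methyl (4E)-5,9-dimethyldeca-4,8-dienoate, via lithium enolate of methyl acetate 3 (not isolated)
Conditions: LiN(iPr)2, THF, −78 °C; then 1, DMPU, −78 to −30 °C
Reagents that add atoms: none
Why: Alkylation of an ester enolate at the primary allylic bromide (SN2) should give the chain-extended ester; the later 6E double bond is carried in from 1 and no stereocenter is formed.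

Step 2
Reactants: 4 methyl (4E)-5,9-dimethyldeca-4,8-dienoate
Product: 6 methyl (4E)-7-(3,3-dimethyloxiran-2-yl)-5-methylhept-4-enoate (racemic), via bromohydrin 5 (not isolated)
Conditions: N-bromosuccinimide, THF/H2O, 0 °C; then K2CO3, MeOH, 20 °C
Reagents that add atoms: water, O
Why: Bromohydrin formation in aqueous THF should prefer the more exposed terminal trisubstituted double bond, and base then closes the epoxide by intramolecular SN2 etherification; the epoxide stereocenter is racemic and is destroyed in step 3.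

Step 3
Reactants: 6 methyl (4E)-7-(3,3-dimethyloxiran-2-yl)-5-methylhept-4-enoate
Product: 7 methyl (4E)-5-methyl-8-oxooct-4-enoate
Conditions: H5IO6, THF/Et2O, 0 °C
Reagents that add atoms: none
Why: Periodic acid opens the epoxide and cleaves the resulting glycol (glycol cleavage) to the aldehyde with loss of acetone, and should leave the trisubstituted alkene and the ester untouched.

Step 4
Reactants: 8 methyl 2-[bis(2,2,2-trifluoroethoxy)phosphoryl]acetate; 9 5-bromo-2-methylpent-2-ene
Product: 11 methyl 2-[bis(2,2,2-trifluoroethoxy)phosphoryl]-6-methylhept-5-enoate (racemic), via sodium carbanion of the phosphonoacetate 10 (not isolated)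
Conditions: NaH, DMF, 0 °C; then 9, Bu4NI (cat.), 50 °C
Reagents that add atoms: none
Why: C-alkylation of the stabilised phosphonoacetate anion by a primary bromide (SN2) should give the α-branched olefination reagent; its stereocenter is racemic and is lost in step 5.

Step 5
Reactants: 7 methyl (4E)-5-methyl-8-oxooct-4-enoate; 11 methyl 2-[bis(2,2,2-trifluoroethoxy)phosphoryl]-6-methylhept-5-enoate
Product: 13 methyl (4E,8Z)-9-(methoxycarbonyl)-5,13-dimethyltetradeca-4,8,12-trienoate, via potassium carbanion of the branched phosphonate 12 (not isolated)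
Conditions: KN(SiMe3)2, 18-crown-6, THF, −78 °C
Reagents that add atoms: none
Why: Still–Gennari olefination: with the electron-poor bis(trifluoroethyl) phosphonate and a dissociated potassium ion, elimination from the kinetic adduct should outrun its equilibration and place the ester cis to the chain (the later 2Z double bond), and the aldehyde reacts in preference to the saturated ester.

Step 6
Reactants: 14 4-fluoro-2,3-dimethylphenol
Product: 15 (4-fluoro-2,3-dimethylphenoxy)tri(propan-2-yl)silane
Conditions: iPr3SiCl, imidazole, DMF, 20 °C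
Reagents that add atoms: chlorotri(propan-2-yl)silane, CC(C)[Si](Cl)(C(C)C)C(C)C
Why: Silylation of the phenol gives a bulky, non-coordinating ether that protects the hydroxyl and shields the ring position next to oxygen for step 7.

Step 7
Reactants: 15 (4-fluoro-2,3-dimethylphenoxy)tri(propan-2-yl)silane; 16 N-methoxy-N-methylacetamide
Product: 19 1-[2-fluoro-3,4-dimethyl-5-[tri(propan-2-yl)silyloxy]phenyl]ethan-1-one, via aryllithium 17 (not isolated), via lithium hemiaminal adduct 18 (not isolated)
Conditions: s-BuLi, TMEDA, THF, −78 °C; then 16, −78 to 0 °C; aq. NH4Cl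
Reagents that add atoms: none
Why: Directed ortho-metalation: fluorine acidifies its ortho C–H and the only other ring C–H lies under the silyl group, so lithiation should occur at the carbon that becomes C4a, and acylation by the N-methoxy-N-methylamide stops at the ketone because the chelated adduct collapses only on work-up.

Step 8
Reactants: 19 1-[2-fluoro-3,4-dimethyl-5-[tri(propan-2-yl)silyloxy]phenyl]ethan-1-one; 13 methyl (4E,8Z)-9-(methoxycarbonyl)-5,13-dimethyltetradeca-4,8,12-trienoate
Product: 22 methyl (2Z,6E)-9-[7,8-dimethyl-4-oxo-6-[tri(propan-2-yl)silyloxy]-4H-chromen-2-yl]-6-methyl-2-(4-methylpent-3-en-1-yl)nona-2,6-dienoate, via lithium enolate of the ketone 20 (not isolated), via lithium 1,3-diketonate 21 (not isolated)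
Conditions: 19 (2 equiv), LiN(SiMe3)2 (2 equiv), THF, −78 °C; then 13, −78 to 20 °C; then DMF, 70 °C; aq. NH4Cl
Reagents that add atoms: none
Why: The enolate 20 attacks the unhindered saturated ester of 13 (Claisen condensation, C2–C3), methoxide leaves and a second equivalent of 20 converts the product into the diketonate 21, whose oxygen on C2 then adds to C8a and expels fluoride through an anionic σ-adduct stabilised by the C4 carbonyl (intramolecular nucleophilic aromatic substitution, O1–C8a). The closest known reaction type is the base-mediated synthesis of chromones and flavones from 2-fluoroaryl methyl ketones and esters or acyl halides. Ring B closes as a six-membered ring by addition–elimination at the aromatic carbon C8a (6-endo with respect to the C4a=C8a bond); the other diketonate oxygen and the central carbon could reach C8a only through a four-membered ring. No stereocenter is formed: the step makes C2 the planar, prochiral β-carbon of a cyclic enone, which is the setting step 9 needs. The selectivities needed are C- over O-acylation (lithium enolate, drain to the stable diketonate), attack at the saturated and not at the conjugated α-branched ester, and survival of the 2Z enoate and the aryl silyl ether; no amide base is left after the condensation, the only base present on warming is sparingly soluble LiOMe, and both esters are methyl esters so ester exchange changes nothing.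

Step 9
Reactants: 22 methyl (2Z,6E)-9-[7,8-dimethyl-4-oxo-6-[tri(propan-2-yl)silyloxy]-4H-chromen-2-yl]-6-methyl-2-(4-methylpent-3-en-1-yl)nona-2,6-dienoate
Product: 25 methyl (2Z,6E)-6-methyl-2-(4-methylpent-3-en-1-yl)-9-[(2S)-2,7,8-trimethyl-4-oxo-6-[tri(propan-2-yl)silyloxy]-3,4-dihydro-2H-chromen-2-yl]nona-2,6-dienoate, via 4-silyloxybenzopyrylium triflate 23 (not isolated), via trimethylsilyl enol ether 24 (not isolated)
Conditions: Me3SiOTf (1.3 equiv), 2,6-di-tert-butyl-4-methylpyridine (0.2 equiv), CH2Cl2, 0 °C; then CuBr·SMe2 (10 mol %), Ph-BPE (12 mol %, whichever enantiomer leads to the 2S product), MeMgBr (1.5 equiv, added over 2 h), −78 °C; then 1 M HCl, THF, 0 °C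
Reagents that add atoms: methylmagnesium bromide, C[Mg]Br
Why: Proposed new method: silylation of the chromone carbonyl gives the aromatic 4-silyloxybenzopyrylium ion 23, a much stronger electrophile at C2 than the 2-alkylchromone itself, and a chiral bisphosphine–methylcopper species formed by transmetalation from slowly added MeMgBr should transfer methyl to C2 faster than the free organomagnesium reagent does; because the cation is flat and C4 is blocked by the silyloxy group, the ligand has only to tell the Re from the Si face of ring B and not methyl from the chain, so that delivery to the Re face gives (2S)-24 and, after hydrolysis, 25; the closest known reaction types are the copper–bisphosphine-catalysed enantioselective conjugate addition of organomagnesium reagents to 2-unsubstituted chromones and to Lewis-acid-activated 4-quinolones and 4-pyridones, and the copper-catalysed enantioselective alkynylation of 4-silyloxybenzopyrylium ions.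

Step 10
Reactants: 25 methyl (2Z,6E)-6-methyl-2-(4-methylpent-3-en-1-yl)-9-[(2S)-2,7,8-trimethyl-4-oxo-6-[tri(propan-2-yl)silyloxy]-3,4-dihydro-2H-chromen-2-yl]nona-2,6-dienoate
Product: 27 methyl (2Z,6E)-6-methyl-2-(4-methylpent-3-en-1-yl)-9-[(2S)-2,7,8-trimethyl-6-[tri(propan-2-yl)silyloxy]-4-(trifluoromethylsulfonyloxy)-2H-chromen-2-yl]nona-2,6-dienoate, via potassium enolate 26 (not isolated)
Conditions: KN(SiMe3)2, THF, −78 °C; then N-(5-chloropyridin-2-yl)bis(trifluoromethanesulfonyl)imide, −78 to −40 °C; aq. NH4Cl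
Reagents that add atoms: N-(5-chloropyridin-2-yl)bis(trifluoromethanesulfonyl)imide, FC(F)(F)S(=O)(=O)N(c1ccc(Cl)cn1)S(=O)(=O)C(F)(F)F
Why: Kinetic enolisation of the aryl ketone (C3 is its only α-carbon with hydrogen) and O-sulfonylation give the enol triflate, which fixes the C3=C4 double bond without a benzylic C4 cation that the chain alkenes could trap; at −78 °C loss of the aryloxide from C2 of the enolate (retro-oxa-Michael ring opening, which would endanger C2) should not compete.

Step 11
Reactants: 27 methyl (2Z,6E)-6-methyl-2-(4-methylpent-3-en-1-yl)-9-[(2S)-2,7,8-trimethyl-6-[tri(propan-2-yl)silyloxy]-4-(trifluoromethylsulfonyloxy)-2H-chromen-2-yl]nona-2,6-dienoate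
Product: 28 methyl (2Z,6E)-6-methyl-2-(4-methylpent-3-en-1-yl)-9-[(2S)-2,7,8-trimethyl-6-[tri(propan-2-yl)silyloxy]-2H-chromen-2-yl]nona-2,6-dienoate
Conditions: Pd(OAc)2 (5 mol %), PPh3, HCO2H, Bu3N, DMF, 60 °C, dark
Reagents that add atoms: none
Why: Palladium-catalysed formate reduction of an enol triflate (oxidative addition, formate exchange, decarboxylation to a palladium hydride, reductive elimination) replaces the triflate by hydrogen and should leave the trisubstituted alkenes, the enoate and the C2 stereocenter untouched.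

Step 12
Reactants: 28 methyl (2Z,6E)-6-methyl-2-(4-methylpent-3-en-1-yl)-9-[(2S)-2,7,8-trimethyl-6-[tri(propan-2-yl)silyloxy]-2H-chromen-2-yl]nona-2,6-dienoate
Product: 30 (2Z,6E)-9-[(2S)-6-hydroxy-2,7,8-trimethyl-2H-chromen-2-yl]-6-methyl-2-(4-methylpent-3-en-1-yl)nona-2,6-dienoic acid (target), via dilithium carboxylate phenoxide 29 (not isolated)
Conditions: LiOH·H2O (10 equiv), THF/MeOH/H2O, 50 °C, argon, dark; then cold 0.5 M HCl to pH 4
Reagents that add atoms: lithium hydroxide, [Li+].[OH-]
Why: Saponification of the methyl ester and hydroxide-induced cleavage of the aryl silyl ether (phenoxide is a good leaving group from silicon) should occur in one operation; oxygen is excluded to protect the electron-rich phenoxide, light is excluded to prevent electrocyclic opening of the chromene at C2, and hydroxide should not add to the α-branched Z-enoate.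

**Compound list**

1 | geranyl bromide, (2E)-1-bromo-3,7-dimethylocta-2,6-diene | CC(C)=CCC/C(C)=C/CBr | starting material
2 | methyl acetate | COC(C)=O | starting material
3 | lithium enolate of methyl acetate (not isolated) | [Li+].[O-]C(=C)OC | intermediate
4 | methyl (4E)-5,9-dimethyldeca-4,8-dienoate | COC(=O)CC/C=C(\C)CCC=C(C)C | intermediate
5 | methyl (4E)-8-bromo-9-hydroxy-5,9-dimethyldec-4-enoate, racemic bromohydrin (not isolated) | COC(=O)CC/C=C(\C)CCC(Br)C(C)(C)O | intermediate
6 | methyl (4E)-7-(3,3-dimethyloxiran-2-yl)-5-methylhept-4-enoate, racemic | COC(=O)CC/C=C(\C)CCC1OC1(C)C | intermediate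
7 | methyl (4E)-5-methyl-8-oxooct-4-enoate | COC(=O)CC/C=C(\C)CCC=O | intermediate
8 | methyl 2-[bis(2,2,2-trifluoroethoxy)phosphoryl]acetate | COC(=O)CP(=O)(OCC(F)(F)F)OCC(F)(F)F | starting material
9 | 5-bromo-2-methylpent-2-ene | CC(C)=CCCBr | starting material
10 | sodium carbanion of 8 (not isolated) | [Na+].COC(=O)[CH-]P(=O)(OCC(F)(F)F)OCC(F)(F)F | intermediate
11 | methyl 2-[bis(2,2,2-trifluoroethoxy)phosphoryl]-6-methylhept-5-enoate, racemic | COC(=O)C(CCC=C(C)C)P(=O)(OCC(F)(F)F)OCC(F)(F)F | intermediate
12 | potassium carbanion of 11 (not isolated) | [K+].COC(=O)[C-](CCC=C(C)C)P(=O)(OCC(F)(F)F)OCC(F)(F)F | intermediate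
13 | methyl (4E,8Z)-9-(methoxycarbonyl)-5,13-dimethyltetradeca-4,8,12-trienoate | COC(=O)CC/C=C(\C)CC/C=C(/CCC=C(C)C)C(=O)OC | intermediate
14 | 4-fluoro-2,3-dimethylphenol | Cc1c(O)ccc(F)c1C | starting material
15 | (4-fluoro-2,3-dimethylphenoxy)tri(propan-2-yl)silane | Cc1c(O[Si](C(C)C)(C(C)C)C(C)C)ccc(F)c1C | intermediate
16 | N-methoxy-N-methylacetamide | CC(=O)N(C)OC | starting material
17 | [2-fluoro-3,4-dimethyl-5-[tri(propan-2-yl)silyloxy]phenyl]lithium (not isolated) | Cc1c(O[Si](C(C)C)(C(C)C)C(C)C)cc([Li])c(F)c1C | intermediate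
18 | lithium 1-[2-fluoro-3,4-dimethyl-5-[tri(propan-2-yl)silyloxy]phenyl]-1-[methoxy(methyl)amino]ethan-1-olate (not isolated) | [Li+].CC([O-])(N(C)OC)c1cc(O[Si](C(C)C)(C(C)C)C(C)C)c(C)c(C)c1F | intermediate
19 | 1-[2-fluoro-3,4-dimethyl-5-[tri(propan-2-yl)silyloxy]phenyl]ethan-1-one | CC(=O)c1cc(O[Si](C(C)C)(C(C)C)C(C)C)c(C)c(C)c1F | intermediate
20 | lithium enolate of 19 (not isolated) | [Li+].C=C([O-])c1cc(O[Si](C(C)C)(C(C)C)C(C)C)c(C)c(C)c1F | intermediate
21 | lithium enolate of methyl (2Z,6E)-12-[2-fluoro-3,4-dimethyl-5-[tri(propan-2-yl)silyloxy]phenyl]-6-methyl-2-(4-methylpent-3-en-1-yl)-10,12-dioxododeca-2,6-dienoate (not isolated) | [Li+].CC(C)=CCC/C(=C/CC/C(C)=C/CCC(=O)[CH-]C(=O)c1cc(O[Si](C(C)C)(C(C)C)C(C)C)c(C)c(C)c1F)C(=O)OC | intermediate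
22 | methyl (2Z,6E)-9-[7,8-dimethyl-4-oxo-6-[tri(propan-2-yl)silyloxy]-4H-chromen-2-yl]-6-methyl-2-(4-methylpent-3-en-1-yl)nona-2,6-dienoate | CC(C)=CCC/C(=C/CC/C(C)=C/CCc1cc(=O)c2cc(O[Si](C(C)C)(C(C)C)C(C)C)c(C)c(C)c2o1)C(=O)OC | intermediate
23 | 4-(trimethylsilyloxy)chromenylium triflate of 22, i.e. 22 silylated on the C4 oxygen (not isolated) | C[Si](C)(C)Oc1cc(CC/C=C(\C)CC/C=C(/CCC=C(C)C)C(=O)OC)[o+]c2c(C)c(C)c(O[Si](C(C)C)(C(C)C)C(C)C)cc12.[O-]S(=O)(=O)C(F)(F)F | intermediate
24 | methyl (2Z,6E)-6-methyl-2-(4-methylpent-3-en-1-yl)-9-[(2S)-2,7,8-trimethyl-6-[tri(propan-2-yl)silyloxy]-4-(trimethylsilyloxy)-2H-chromen-2-yl]nona-2,6-dienoate (not isolated) | CC(C)=CCC/C(=C/CC/C(C)=C/CC[C@@]1(C)C=C(O[Si](C)(C)C)c2cc(O[Si](C(C)C)(C(C)C)C(C)C)c(C)c(C)c2O1)C(=O)OC | intermediate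
25 | methyl (2Z,6E)-6-methyl-2-(4-methylpent-3-en-1-yl)-9-[(2S)-2,7,8-trimethyl-4-oxo-6-[tri(propan-2-yl)silyloxy]-3,4-dihydro-2H-chromen-2-yl]nona-2,6-dienoate | CC(C)=CCC/C(=C/CC/C(C)=C/CC[C@@]1(C)CC(=O)c2cc(O[Si](C(C)C)(C(C)C)C(C)C)c(C)c(C)c2O1)C(=O)OC | intermediate
26 | potassium enolate of 25 (not isolated) | [K+].CC(C)=CCC/C(=C/CC/C(C)=C/CC[C@@]1(C)C=C([O-])c2cc(O[Si](C(C)C)(C(C)C)C(C)C)c(C)c(C)c2O1)C(=O)OC | intermediate
27 | methyl (2Z,6E)-6-methyl-2-(4-methylpent-3-en-1-yl)-9-[(2S)-2,7,8-trimethyl-6-[tri(propan-2-yl)silyloxy]-4-(trifluoromethylsulfonyloxy)-2H-chromen-2-yl]nona-2,6-dienoate | CC(C)=CCC/C(=C/CC/C(C)=C/CC[C@@]1(C)C=C(OS(=O)(=O)C(F)(F)F)c2cc(O[Si](C(C)C)(C(C)C)C(C)C)c(C)c(C)c2O1)C(=O)OC | intermediate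
28 | methyl (2Z,6E)-6-methyl-2-(4-methylpent-3-en-1-yl)-9-[(2S)-2,7,8-trimethyl-6-[tri(propan-2-yl)silyloxy]-2H-chromen-2-yl]nona-2,6-dienoate | CC(C)=CCC/C(=C/CC/C(C)=C/CC[C@@]1(C)C=Cc2cc(O[Si](C(C)C)(C(C)C)C(C)C)c(C)c(C)c2O1)C(=O)OC | intermediate
29 | dilithium salt of 30, carboxylate and phenoxide (not isolated) | [Li+].[Li+].CC(C)=CCC/C(=C/CC/C(C)=C/CC[C@@]1(C)C=Cc2cc([O-])c(C)c(C)c2O1)C(=O)[O-] | intermediate
30 | (2Z,6E)-9-[(2S)-6-hydroxy-2,7,8-trimethyl-2H-chromen-2-yl]-6-methyl-2-(4-methylpent-3-en-1-yl)nona-2,6-dienoic acid | CC(C)=CCC/C(=C/CC/C(C)=C/CC[C@@]1(C)C=Cc2cc(O)c(C)c(C)c2O1)C(=O)O | target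

**Step count and risks**

Total step count: 12. Longest linear sequence: 9 steps (1, 2, 3, 5, 8, 9, 10, 11, 12).

Steps most likely to fail:

Step 9 (bears the label). The uncatalysed addition of the organomagnesium reagent to the pyrylium ion, or to the enoate ester, may outrun the copper-catalysed pathway, and the ligand may discriminate the two faces of C2 poorly, since a 2-substituent is new for this catalyst class; the enantiomer of the ligand is to be chosen so that (2S)-24 is formed. The fallback sets out from 22 and comes back at 25 and uses known chemistry with resolution in place of asymmetric catalysis. Racemic conjugate methylation of the 2-alkylchromone with Me2CuLi and Me3SiCl (THF, −78 °C) would give the racemic trimethylsilyl enol ether F1. Dilute HCl would give the racemic chromanone F2. Preparative chromatography on a chiral stationary phase (cellulose tris(3,5-dimethylphenylcarbamate), CO2/MeOH) would separate 25 from the (2R)-chromanone F3.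

Step 8. Reversible conjugate addition of methoxide during the warm ring closure may isomerise the 2Z enoate; condensation may occur at the conjugated ester; or the aryl silyl ether may be cleaved before fluoride is displaced, which would stop the ring closure. The fallback sets out from 7 and comes back at 22, and brings the Z-enoate in only after ring B is closed. Acetalisation of 7 (HC(OMe)3, pyridinium p-toluenesulfonate, MeOH) would give methyl (4E)-8,8-dimethoxy-5-methyloct-4-enoate F4. Condensation with 20 under the conditions of step 8 would give the lithium 1,3-diketonate of the acetal series F5 and from it the chromone acetal F6. Hydrolysis (pyridinium p-toluenesulfonate, acetone/H2O, 50 °C) would give the chromone aldehyde F7. Still–Gennari olefination of F7 with 11 (via 12, as in step 5) would give 22.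

Step 7. Lithiation may occur at a benzylic methyl group or next to the silyloxy group, or the aryllithium may lose LiF to an aryne if the temperature rises. The fallback sets out from 15 and comes back at 19, and replaces deprotonation by sterically controlled C–H borylation. Borylation with [Ir(OMe)(cod)]2, 4,4'-di-tert-butyl-2,2'-bipyridine and bis(pinacolato)diboron (THF, 80 °C) should take place at the C–H next to the small fluorine and give the aryl pinacol boronate F8. Palladium-catalysed acylative cross-coupling of F8 with acetic anhydride (Pd(OAc)2, P(4-MeOC6H4)3, wet THF, 60 °C) would give 19.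

**Further compounds**

F1 | step 9 | racemic methyl (2Z,6E)-6-methyl-2-(4-methylpent-3-en-1-yl)-9-[2,7,8-trimethyl-6-[tri(propan-2-yl)silyloxy]-4-(trimethylsilyloxy)-2H-chromen-2-yl]nona-2,6-dienoate | CC(C)=CCC/C(=C/CC/C(C)=C/CCC1(C)C=C(O[Si](C)(C)C)c2cc(O[Si](C(C)C)(C(C)C)C(C)C)c(C)c(C)c2O1)C(=O)OC
F2 | step 9 | racemic chromanone, (2RS) form of 25 | CC(C)=CCC/C(=C/CC/C(C)=C/CCC1(C)CC(=O)c2cc(O[Si](C(C)C)(C(C)C)C(C)C)c(C)c(C)c2O1)C(=O)OC
F3 | step 9 | (2R)-chromanone, enantiomer of 25 | CC(C)=CCC/C(=C/CC/C(C)=C/CC[C@]1(C)CC(=O)c2cc(O[Si](C(C)C)(C(C)C)C(C)C)c(C)c(C)c2O1)C(=O)OC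
F4 | step 8 | methyl (4E)-8,8-dimethoxy-5-methyloct-4-enoate | COC(=O)CC/C=C(\C)CCC(OC)OC
F5 | step 8 | lithium enolate of (6E)-1-[2-fluoro-3,4-dimethyl-5-[tri(propan-2-yl)silyloxy]phenyl]-10,10-dimethoxy-7-methyldec-6-ene-1,3-dione | [Li+].COC(OC)CC/C(C)=C/CCC(=O)[CH-]C(=O)c1cc(O[Si](C(C)C)(C(C)C)C(C)C)c(C)c(C)c1F
F6 | step 8 | 2-[(3E)-7,7-dimethoxy-4-methylhept-3-en-1-yl]-7,8-dimethyl-6-[tri(propan-2-yl)silyloxy]-4H-chromen-4-one | COC(OC)CC/C(C)=C/CCc1cc(=O)c2cc(O[Si](C(C)C)(C(C)C)C(C)C)c(C)c(C)c2o1
F7 | step 8 | (4E)-7-[7,8-dimethyl-4-oxo-6-[tri(propan-2-yl)silyloxy]-4H-chromen-2-yl]-4-methylhept-4-enal | O=CCC/C(C)=C/CCc1cc(=O)c2cc(O[Si](C(C)C)(C(C)C)C(C)C)c(C)c(C)c2o1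
F8 | step 7 | 2-[2-fluoro-3,4-dimethyl-5-[tri(propan-2-yl)silyloxy]phenyl]-4,4,5,5-tetramethyl-1,3,2-dioxaborolane | CC1(C)OB(OC1(C)C)c1cc(O[Si](C(C)C)(C(C)C)C(C)C)c(C)c(C)c1F
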